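All runs come from a simulation for an exercise, and the scatter is random.

1. I started from the late readings. At 40.0 min, Wednesday's run held 13.1% free monomer and Saturday's 13.3%, from charges of 0.13 M and 0.29 M. Their mean gave 2.02 for S, the reach: the natural logarithm of charged over late free monomer.

all flasks: initiator 0.38 mM

|  | free monomer | remark | time |
|---|---|---|---|
| Wednesday's | 0.13 M | run made earlier |  |
| Saturday's | 0.29 M | run made earlier |  |
| flask | 0.19 M |  | 1.0 h |

| run | time / min | monomer in chains / % | free monomer / % |
|---|---|---|---|
| Wednesday's | 10.0 | 68.3 | 31.4 |
| Wednesday's | 20.0 | 80.9 | 19.2 |
| Wednesday's | 25.0 | 82.9 | 16.5 |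
| Wednesday's | 40.0 | 85.2 | 13.1 |
| Saturday's | 3.00 | 34.6 | 63.9 |
| Saturday's | 6.00 | 54.9 | 44.8 |
| Saturday's | 15.0 | 76.1 | 23.7 |
| Saturday's | 40.0 | 86.0 | 13.3 |

(standard deviation of a reading: 0.5 percentage points)

- average number of monomer units in a chain (living and dead chains, two that joined counted as one) at 1.0 h
- part of the free monomer that has reacted at 1.0 h

- the average divides the monomer in chains by the number of chains, living and dead together; two radicals that join make one chain
- the earlier runs do not show the number of chains; that part of a forecast is a guess

2. I began with the main step. I took growth as pseudo-first-order in free monomer, at the slope of Saturday's first reading, 0.149 min⁻¹. Held to 1.0 h, that slope left 0.0129% free monomer, far below the late readings.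

3. I added the dying of the radicals. I took the slope to fall away and free monomer to stop near exp(−S). For c, the part of the free monomer that has reacted, my reckoning for the flask was 86.8%.

4. I added the balance of initiator, the smaller charge. I took one initiator to give two radicals, and two that join make one chain. So I assumed one chain per initiator charged. For dp, the average number of monomer units in a chain, that gave 434 in the flask. The runs show no chains, so this was a guess. I also assumed that radicals made in proportion to initiator and lost in pairs make S scale with the square root of initiator. Both runs had 0.38 mM, so they could not test this.

5. The forecast said dp = 460 and c = 87.5%, on the ground that “the active centres die off and conversion stalls”. Both stood higher than my figures.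

6. The flask gave dp = 429 and c = 87.2%, so the forecast stood.

    initiator → 2 initiating radical (k = 0.00270 s⁻¹)
    free monomer + initiating radical → growing radical + monomer in chains (k = 7.00 × 10⁵ M⁻¹ s⁻¹)
    free monomer + growing radical → monomer in chains + growing radical, rate k3*[growing radical]*[free monomer] (k = 18000 M⁻¹ s⁻¹)
    2 growing radical → dead chain (k = 4.30 × 10⁷ M⁻¹ s⁻¹)
    monomer in chains → over-reaction product (k = 4.90 × 10⁻⁶ s⁻¹)

At 0.0666 h in the flask, the half-life of initiator by its own breakdown was 0.071 h, shorter than the 0.096 h of free monomer by its step to monomer in chains, and at 1.00 h the flask held 0.00601% of its initiator charge beside 12.8% free monomer, against 13.3% from S. The flask's c moved by 4 points with its initiator at 0.287 mM or 0.529 mM, all else held. For the neighbour flask with 6.5 × 10⁻⁴ M of initiator, S scaled by the square root gave 7.08% free monomer and dp = 272, and that flask held 6.8% free monomer and gave dp = 268.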